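## Retrosynthetic overview

- The (2S)-flavanone target is traced back through its 7-O-silyl ether to a (2S,4S)-4-allyloxyflavan. The C4 carbonyl is carried as an allyl ether that is later cleaved and oxidised, so C4 is a temporary stereocentre and only C2 has to be secured.
- Key disconnection: C3–C4 and O1–C2 of the pyran ring (O1–C2–C3–C4–C4a–C8a), the only ring formed in the route. The strategy rests on reading O1–C8a–C4a–C4 as the heterodiene of a salicylaldehyde whose formyl carbon supplies the oxidation level of C4, and C2–C3 with the 4-methoxyphenyl group on C2 as the electron-rich alkene 4-methoxystyrene.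
- The two are joined with allyl alcohol in a chiral phosphoric acid-catalysed oxa-[4+2] annulation of an O-allyl oxocarbenium ion (a protonated 4-allyloxy ortho-quinone methide).
- The salicylaldehyde, 4-silyloxy-2-hydroxy-3,5-diprenylbenzaldehyde, comes from 2,4-dihydroxybenzaldehyde by bis-O-allylation, double Claisen rearrangement, cross-metathesis with 2-methylbut-2-ene and selective 4-O-silylation. Both benzene rings are bought as arenes.

Key step: step 5

Assumption: the sense of induction of a given catalyst enantiomer cannot be predicted with confidence for this new reaction; (R)-TRIP is written, and its antipode would be used if the 2R series were found to form.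

## Route

Step 1
Reactants: 1 2,4-dihydroxybenzaldehyde
Product: 2 2,4-bis(allyloxy)benzaldehyde
Conditions: allyl bromide (2.5 equiv), K2CO3, DMF, 60 °C
Reagents that add atoms: allyl bromide, C=CCBr
Why: Williamson ether synthesis; both phenoxides are O-alkylated by the unhindered allylic bromide, the chelated 2-hydroxyl needing the polar solvent and gentle heating.

Step 2
Reactants: 2 2,4-bis(allyloxy)benzaldehyde
Product: 3 3,5-diallyl-2,4-dihydroxybenzaldehyde
Conditions: N,N-diethylaniline, 200 °C, argon
Reagents that add atoms: none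
Why: double aromatic Claisen rearrangement; C1 is blocked by the formyl group, so every ortho and para ([3,3] then Cope) pathway of the two allyl groups converges on C3 and C5.

Step 3
Reactants: 3 3,5-diallyl-2,4-dihydroxybenzaldehyde
Product: 4 2,4-dihydroxy-3,5-bis(3-methylbut-2-en-1-yl)benzaldehyde
Conditions: Grubbs II (5 mol%), 2-methylbut-2-ene/CH2Cl2, 40 °C
Reagents that add atoms: 2-methylbut-2-ene, CC=C(C)C
Why: olefin cross-metathesis; excess 2-methylbut-2-ene should convert each terminal allyl group into the trisubstituted prenyl group with loss of propene, and free phenols and the aldehyde are tolerated by the ruthenium carbene.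

Step 4
Reactants: 4 2,4-dihydroxy-3,5-bis(3-methylbut-2-en-1-yl)benzaldehyde
Product: 5 4-(tert-butyldimethylsilyloxy)-2-hydroxy-3,5-bis(3-methylbut-2-en-1-yl)benzaldehyde
Conditions: TBSCl (1.1 equiv), imidazole, DMF, 0 °C to rt
Reagents that add atoms: tert-butyldimethylsilyl chloride, CC(C)(C)[Si](C)(C)Cl
Why: selective silyl ether formation; the 4-hydroxyl (para to the formyl group, not chelated) is the more acidic and more nucleophilic one, while the 2-hydroxyl is locked in a hydrogen bond to the aldehyde and stays free for the annulation.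

Step 5
Reactants: 5 4-(tert-butyldimethylsilyloxy)-2-hydroxy-3,5-bis(3-methylbut-2-en-1-yl)benzaldehyde; 6 allyl alcohol; 7 4-methoxystyrene
Product: 10 (2S,4S)-4-(allyloxy)-7-(tert-butyldimethylsilyloxy)-2-(4-methoxyphenyl)-6,8-bis(3-methylbut-2-en-1-yl)chromane, via O-allyl oxocarbenium ion 8 (not isolated), via anisyl-stabilised benzylic cation 9 (not isolated)
Conditions: 6 (1.5 equiv), 7 (3 equiv), (R)-TRIP (10 mol%), 5 Å MS, toluene, 0 °C
Reagents that add atoms: none
Why: Proposed new method: the phosphoric acid should condense 5 with allyl alcohol (water goes to the sieves) to the O-allyl oxocarbenium ion 8, an O-protonated 4-allyloxy ortho-quinone methide held to the chiral phosphate by ion pairing and by a hydrogen bond from the C8a hydroxyl; the CH2 terminus of 4-methoxystyrene then attacks its carbenium carbon (C3–C4 bond) and the anisyl-stabilised cation 9 is captured by the phenol oxygen (O1–C2 bond). The closest known reaction types are the achiral acid-catalysed three-component synthesis of 2,4-cis-4-alkoxyflavans from salicylaldehydes, alcohols or orthoformates and styrenes, and chiral phosphoric acid-catalysed [4+2] cycloadditions of ortho-quinone methides with electron-rich alkenes; an intermolecular enantioselective merger of the two has not been shown. The pyran ring closes by 6-exo-trig attack of the phenol oxygen on the quinoid (para-quinone methide oxocarbenium) form of 9, so that the whole is a stepwise, asynchronous inverse-demand oxa-[4+2] annulation. C4 is set in the C–C bond formation by the phosphate, which should shield one face of 8, and C2 is set in the ring closure through a chair-like transition state with the anisyl and allyloxy groups pseudo-equatorial (2,4-cis), which relays the catalyst-controlled C4 configuration to C2. The step needs enantioface control, cis selectivity (a trans isomer arising from the same first step would carry 2R and is to be removed by chromatography before C4 is oxidised) and chemoselectivity for the styrene over the prenyl alkenes. The last is secured by the higher π-nucleophilicity of 4-methoxystyrene (used in excess) and the stability of the cation it gives, while the O7 silyl ether and the O1 hydroxyl stabilise 8 and the silyl group keeps O7 from adding to the flanking prenyl groups under acid.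

Step 6
Reactants: 10 (2S,4S)-4-(allyloxy)-7-(tert-butyldimethylsilyloxy)-2-(4-methoxyphenyl)-6,8-bis(3-methylbut-2-en-1-yl)chromane
Product: 12 (2S,4S)-7-(tert-butyldimethylsilyloxy)-2-(4-methoxyphenyl)-6,8-bis(3-methylbut-2-en-1-yl)chroman-4-ol, via (E)-prop-1-enyl ether 11 (not isolated)
Conditions: [Ir(cod)(PMePh2)2]PF6 (3 mol%, H2-activated, then degassed), THF, rt; then aq. HCl (pH 2), THF, 0 °C to rt
Reagents that add atoms: none
Why: transition-metal allyl-to-propenyl isomerisation followed by enol ether hydrolysis; the cationic iridium hydride should move only the terminal allyl double bond (the trisubstituted prenyl alkenes are inert), and hydrolysis of 11 by C-protonation at pH 2 leaves the C4–O bond, both stereocentres and the aryl silyl ether intact.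

Step 7
Reactants: 12 (2S,4S)-7-(tert-butyldimethylsilyloxy)-2-(4-methoxyphenyl)-6,8-bis(3-methylbut-2-en-1-yl)chroman-4-ol
Product: 13 (2S)-7-(tert-butyldimethylsilyloxy)-2-(4-methoxyphenyl)-6,8-bis(3-methylbut-2-en-1-yl)chroman-4-one
Conditions: Dess–Martin periodinane (1.3 equiv), pyridine, CH2Cl2, 0 °C to rt
Reagents that add atoms: none
Why: Dess–Martin oxidation of the secondary benzylic alcohol under buffered, non-enolising conditions should give the flavanone, erase the temporary C4 stereocentre and leave C2, the prenyl alkenes and the silyl ether untouched.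

Step 8
Reactants: 13 (2S)-7-(tert-butyldimethylsilyloxy)-2-(4-methoxyphenyl)-6,8-bis(3-methylbut-2-en-1-yl)chroman-4-one
Product: 14 (2S)-7-hydroxy-2-(4-methoxyphenyl)-6,8-bis(3-methylbut-2-en-1-yl)chroman-4-one (the target natural product)
Conditions: TBAF (1.1 equiv), AcOH (1.3 equiv), THF, 0 °C
Reagents that add atoms: none
Why: fluoride-mediated silyl ether cleavage, fast for an aryl silyl ether para to a carbonyl; the acetic acid buffer protonates the phenoxide at once, which suppresses the base-induced retro-oxa-Michael opening to the 2'-hydroxychalcone, the only pathway that would racemise C2.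

## Compound list

1 | 2,4-dihydroxybenzaldehyde | O=Cc1ccc(O)cc1O | starting material
2 | 2,4-bis(allyloxy)benzaldehyde | O=Cc1ccc(OCC=C)cc1OCC=C | intermediate
3 | 3,5-diallyl-2,4-dihydroxybenzaldehyde | O=Cc1cc(CC=C)c(O)c(CC=C)c1O | intermediate
4 | 2,4-dihydroxy-3,5-bis(3-methylbut-2-en-1-yl)benzaldehyde | O=Cc1cc(CC=C(C)C)c(O)c(CC=C(C)C)c1O | intermediate
5 | 4-(tert-butyldimethylsilyloxy)-2-hydroxy-3,5-bis(3-methylbut-2-en-1-yl)benzaldehyde | O=Cc1cc(CC=C(C)C)c(O[Si](C)(C)C(C)(C)C)c(CC=C(C)C)c1O | intermediate
6 | allyl alcohol | C=CCO | starting material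
7 | 4-methoxystyrene | C=Cc1ccc(OC)cc1 | starting material
8 | O-allyl oxocarbenium ion of 5 (protonated 4-allyloxy ortho-quinone methide, chiral phosphate ion pair; cation shown) | C=CC[O+]=Cc1cc(CC=C(C)C)c(O[Si](C)(C)C(C)(C)C)c(CC=C(C)C)c1O | intermediate (not isolated)
9 | (3S)-3-(allyloxy)-3-[4-(tert-butyldimethylsilyloxy)-2-hydroxy-3,5-bis(3-methylbut-2-en-1-yl)phenyl]-1-(4-methoxyphenyl)propyl cation | COc1ccc([CH+]C[C@H](OCC=C)c2cc(CC=C(C)C)c(O[Si](C)(C)C(C)(C)C)c(CC=C(C)C)c2O)cc1 | intermediate (not isolated)
10 | (2S,4S)-4-(allyloxy)-7-(tert-butyldimethylsilyloxy)-2-(4-methoxyphenyl)-6,8-bis(3-methylbut-2-en-1-yl)chromane (2,4-cis) | COc1ccc([C@@H]2C[C@H](OCC=C)c3cc(CC=C(C)C)c(O[Si](C)(C)C(C)(C)C)c(CC=C(C)C)c3O2)cc1 | intermediate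
11 | (2S,4S)-7-(tert-butyldimethylsilyloxy)-2-(4-methoxyphenyl)-6,8-bis(3-methylbut-2-en-1-yl)-4-[(E)-prop-1-en-1-yloxy]chromane | COc1ccc([C@@H]2C[C@H](O/C=C/C)c3cc(CC=C(C)C)c(O[Si](C)(C)C(C)(C)C)c(CC=C(C)C)c3O2)cc1 | intermediate (not isolated)
12 | (2S,4S)-7-(tert-butyldimethylsilyloxy)-2-(4-methoxyphenyl)-6,8-bis(3-methylbut-2-en-1-yl)chroman-4-ol | COc1ccc([C@@H]2C[C@H](O)c3cc(CC=C(C)C)c(O[Si](C)(C)C(C)(C)C)c(CC=C(C)C)c3O2)cc1 | intermediate
13 | (2S)-7-(tert-butyldimethylsilyloxy)-2-(4-methoxyphenyl)-6,8-bis(3-methylbut-2-en-1-yl)chroman-4-one | COc1ccc([C@@H]2CC(=O)c3cc(CC=C(C)C)c(O[Si](C)(C)C(C)(C)C)c(CC=C(C)C)c3O2)cc1 | intermediate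
14 | (2S)-7-hydroxy-2-(4-methoxyphenyl)-6,8-bis(3-methylbut-2-en-1-yl)chroman-4-one (the target natural product) | COc1ccc([C@@H]2CC(=O)c3cc(CC=C(C)C)c(O)c(CC=C(C)C)c3O2)cc1 | target

## Step count and risks

Total step count: 8. Longest linear sequence: 8 steps (1 to 14).

**Steps most likely to fail**

1. Step 5 (Proposed new method).
   - What may go wrong: the phosphoric acid may be too weak to ionise the hemiacetal, so that little cation forms (a more acidic chiral N-triflyl phosphoramide would be the first adjustment within the method).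
   - The styrene may oligomerise cationically, a prenyl alkene may add to the cation or to the 2-hydroxyl, or the silyl group may be transferred to the phosphate.
   - Facial selectivity may be low, and re-ionisation at C4 or C2 of the product may erode the cis selectivity and the enantiomeric purity.
   - Fallback by known chemistry, from 5 back to the route at 13, in which C2 is set by asymmetric conjugate arylation of a chromone: addition of ethynylmagnesium bromide (3 equiv, the first equivalent being consumed by the phenol) to 5 (THF, −78 to 0 °C) should give racemic 1-[4-(tert-butyldimethylsilyloxy)-2-hydroxy-3,5-bis(3-methylbut-2-en-1-yl)phenyl]prop-2-yn-1-ol F1. Oxidation with MnO2 (CH2Cl2, rt) gives 1-[4-(tert-butyldimethylsilyloxy)-2-hydroxy-3,5-bis(3-methylbut-2-en-1-yl)phenyl]prop-2-yn-1-one F2. Amine-promoted 6-endo-dig cyclisation (Et2NH, CH2Cl2, rt) gives 7-(tert-butyldimethylsilyloxy)-6,8-bis(3-methylbut-2-en-1-yl)-4H-chromen-4-one F3. Pd(II)/pyridine-oxazoline-catalysed asymmetric conjugate addition of 4-methoxyphenylboronic acid (Pd(OCOCF3)2, t-BuPyOx of the configuration that delivers 2S, NH4PF6, H2O, ClCH2CH2Cl, 60 °C) then gives 13, and step 8 follows.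

2. Step 6.
   - What may go wrong: ionisation at C4 during the acidic hydrolysis, followed by elimination to the flav-3-ene, or reduction of alkenes by hydrogen left on the iridium catalyst.
   - Fallback, from 10 directly to 12 under non-acidic conditions: NiCl2(dppp)-catalysed hydroalumination of the terminal allyl double bond with DIBAL-H (toluene, 0 °C), followed by β-alkoxide elimination and Rochelle-salt work-up. The trisubstituted prenyl alkenes do not react (no new compound; F0).

3. Step 2.
   - What may go wrong: migration to C1 with loss of the formyl group, cyclisation of the ortho-allylphenols to 2-methyl-2,3-dihydrobenzofurans at the high temperature, or an incomplete second rearrangement.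
   - Fallback, from 1 back to the route at 4 (replacing steps 1 to 3) by halogenation and cross-coupling: iodination of 1 with N-iodosuccinimide (2.2 equiv, cat. TFA, MeCN) should give 2,4-dihydroxy-3,5-diiodobenzaldehyde F4. Acetylation (Ac2O, pyridine, DMAP) gives 2,4-diacetoxy-3,5-diiodobenzaldehyde F5, which masks the acidic phenols that would otherwise protodestannylate the allylic stannane. Double Stille coupling with tributyl(3-methylbut-2-en-1-yl)stannane (Pd(PPh3)4, DMF, 90 °C) gives 2,4-diacetoxy-3,5-bis(3-methylbut-2-en-1-yl)benzaldehyde F6. Methanolysis (K2CO3, MeOH, 0 °C) then gives 4.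

Further compounds
F1 | step 5 | racemic 1-[4-(tert-butyldimethylsilyloxy)-2-hydroxy-3,5-bis(3-methylbut-2-en-1-yl)phenyl]prop-2-yn-1-ol | C#CC(O)c1cc(CC=C(C)C)c(O[Si](C)(C)C(C)(C)C)c(CC=C(C)C)c1O
F2 | step 5 | 1-[4-(tert-butyldimethylsilyloxy)-2-hydroxy-3,5-bis(3-methylbut-2-en-1-yl)phenyl]prop-2-yn-1-one | C#CC(=O)c1cc(CC=C(C)C)c(O[Si](C)(C)C(C)(C)C)c(CC=C(C)C)c1O
F3 | step 5 | 7-(tert-butyldimethylsilyloxy)-6,8-bis(3-methylbut-2-en-1-yl)-4H-chromen-4-one | O=c1ccoc2c(CC=C(C)C)c(O[Si](C)(C)C(C)(C)C)c(CC=C(C)C)cc12
F0 | step 6 | none | none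
F4 | step 2 | 2,4-dihydroxy-3,5-diiodobenzaldehyde | O=Cc1cc(I)c(O)c(I)c1O
F5 | step 2 | 2,4-diacetoxy-3,5-diiodobenzaldehyde | CC(=O)Oc1c(I)cc(C=O)c(OC(C)=O)c1I
F6 | step 2 | 2,4-diacetoxy-3,5-bis(3-methylbut-2-en-1-yl)benzaldehyde | CC(=O)Oc1c(CC=C(C)C)cc(C=O)c(OC(C)=O)c1CC=C(C)C
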